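## Retrosynthetic overview

- The target comes from 14-O-acetylation of 38. The γ-lactone is closed last (O–C7 bond) by a divalent-palladium 1,4-oxidation of seco-acid 37, in which the C19 carboxyl adds to C7 of the exocyclic diene C16=C5–C6=C7 and acetate adds to C16. The enabling feature is the O–C7–C6=C5–C16–O unit (a but-2-ene-1,4-diol diester spanning the lactone and the ten-membered ring), with C19 held γ to C7 through C17–C8.
- The ten-membered ring is closed just before (C6=C7) by ethene enyne cross-metathesis followed by ring-closing metathesis of alkyne acid 35. The C2–C6 chain comes from a catalytic ynone aldol (C2) and an Evans–Tishchenko reduction (C4, acetate on O2).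
- C8 and C17 are set on a temporary C9-lactone (samarium Reformatsky, dianion methylation), which is then reduced open. C9 comes from a Felkin–Anh addition of lithiated methoxyallene, and C10 from a Still–Wittig [2,3]-shift from the C12 carbinol.
- The cyclohexene ring is made first, from 2-methylcyclohexane-1,3-dione: C-allylation, yeast desymmetrisation (C1, C14), enone formation, epoxidation and Wharton transposition.
- Ring order: cyclohexene, then temporary γ-lactone (made and opened), then ten-membered ring, then γ-lactone.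

Key step: step 28

Remark: locants C1–C20 in the names are the briarane locants of the target (C1 quaternary ring carbon with methyl C15; C16 acetoxymethyl carbon; C17/C18/C19 lactone methine, methyl, carbonyl); "β" is the face of the cyclohexene ring that carries C15.

## Route

Step 1
Reactants: 1 2-methylcyclohexane-1,3-dione; 2 allyl bromide
Product: 3 2-allyl-2-methylcyclohexane-1,3-dione
Conditions: NaOH (1 M aq.), 25 °C
Reagents that add atoms: none
Why: C-alkylation of the stabilised enolate of a cyclic 1,3-dione with an allylic halide in aqueous base is a standard route to 2,2-disubstituted 1,3-diones.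

Step 2
Reactants: 3 2-allyl-2-methylcyclohexane-1,3-dione
Product: 4 (2S,3S)-2-allyl-3-hydroxy-2-methylcyclohexan-1-one
Conditions: baker's yeast, D-glucose, H2O, 30 °C
Reagents that add atoms: none
Why: Enzymatic desymmetrisation of a prochiral 2,2-disubstituted cyclohexane-1,3-dione reduces one enantiotopic carbonyl, which should set the quaternary C1 and the carbinol C14 together with the hydroxyl cis to the allyl group, as is known for this substrate class.

Step 3
Reactants: 4 (2S,3S)-2-allyl-3-hydroxy-2-methylcyclohexan-1-one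
Product: 5 (2S,3S)-2-allyl-3-(tert-butyldimethylsilyloxy)-2-methylcyclohexan-1-one
Conditions: TBSCl, imidazole, DMF, 25 °C
Reagents that add atoms: tert-butyldimethylsilyl chloride, CC(C)(C)[Si](C)(C)Cl
Why: Silyl ether formation shields the β-hydroxy ketone from retro-aldol cleavage in the basic steps that follow.

Step 4
Reactants: 5 (2S,3S)-2-allyl-3-(tert-butyldimethylsilyloxy)-2-methylcyclohexan-1-one
Product: 6 (2S,3S)-3-(tert-butyldimethylsilyloxy)-2-methyl-2-[(E)-prop-1-enyl]cyclohexan-1-one
Conditions: RuHCl(CO)(PPh3)3 (5 mol %), toluene, 80 °C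
Reagents that add atoms: none
Why: Ruthenium-hydride-catalysed olefin isomerisation moves the terminal double bond to the preferred internal (E) position, so that ozonolysis leaves C2 as a one-carbon aldehyde on C1.

Step 5
Reactants: 6 (2S,3S)-3-(tert-butyldimethylsilyloxy)-2-methyl-2-[(E)-prop-1-enyl]cyclohexan-1-one
Product: 8 (2R,3S)-3-(tert-butyldimethylsilyloxy)-2-(1,3-dioxolan-2-yl)-2-methylcyclohexan-1-one, via keto aldehyde 7 (not isolated)
Conditions: O3, CH2Cl2, −78 °C; Me2S, −78 → 25 °C; then HOCH2CH2OH, PPTS, MgSO4, 25 °C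
Reagents that add atoms: ethane-1,2-diol, OCCO; ozone, [O-][O+]=O (its oxygen is carried by 7 and leaves again as water)
Why: Ozonolysis cleaves the only olefin, and the neopentyl aldehyde is acetalised in preference to the hindered ring ketone, so C2 is carried at the aldehyde level through all base and hydride steps.

Step 6
Reactants: 8 (2R,3S)-3-(tert-butyldimethylsilyloxy)-2-(1,3-dioxolan-2-yl)-2-methylcyclohexan-1-one
Product: 9 (2R,3S)-3-(tert-butyldimethylsilyloxy)-2-(1,3-dioxolan-2-yl)-2,6-dimethylcyclohexan-1-one (both C6 epimers; C6 = briarane C11)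
Conditions: LiN(iPr)2, THF, −78 °C; MeI, −78 → 0 °C
Reagents that add atoms: iodomethane, CI
Why: Kinetic enolate alkylation; only C11 can enolise because C1 is quaternary, and the new centre becomes trigonal in the next step.

Step 7
Reactants: 9 (2R,3S)-3-(tert-butyldimethylsilyloxy)-2-(1,3-dioxolan-2-yl)-2,6-dimethylcyclohexan-1-one
Product: 10 (5S,6R)-5-(tert-butyldimethylsilyloxy)-6-(1,3-dioxolan-2-yl)-2,6-dimethylcyclohex-2-en-1-one
Conditions: IBX (2-iodoxybenzoic acid), 4-methoxypyridine N-oxide, DMSO, 25–40 °C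
Reagents that add atoms: none
Why: IBX-mediated α,β-dehydrogenation of a ketone gives the endocyclic 2-methyl enone, the only regiochemistry open to this ketone.

Step 8
Reactants: 10 (5S,6R)-5-(tert-butyldimethylsilyloxy)-6-(1,3-dioxolan-2-yl)-2,6-dimethylcyclohex-2-en-1-one
Product: 11 β-epoxy ketone (2,3-epoxide of 10, epoxide oxygen cis to the C6 methyl and trans to the silyloxy group)
Conditions: H2O2 (30 % aq.), NaOH (0.5 equiv), MeOH, 0 °C
Reagents that add atoms: hydrogen peroxide, OO
Why: Weitz–Scheffer nucleophilic epoxidation; axial attack of hydroperoxide at C12 anti to the C14 silyloxy group, as in 5-substituted 2-methylcyclohexenones, should place the epoxide on the β face.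

Step 9
Reactants: 11 β-epoxy ketone
Product: 12 allylic alcohol: 4-(1,3-dioxolan-2-yl)-5-(tert-butyldimethylsilyloxy)-2,4-dimethylcyclohex-2-en-1-ol, hydroxyl (briarane 12β-OH) cis to the C4 methyl and trans to the silyloxy group
Conditions: N2H4·H2O, AcOH (cat.), MeOH, 0 → 25 °C
Reagents that add atoms: none
Why: Wharton transposition; the hydrazone of the epoxy ketone fragments with loss of dinitrogen to the C10=C11 olefin and the C12 alcohol, whose configuration is that of the epoxide C–O bond.

Step 10
Reactants: 12 allylic alcohol (12β-OH)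
Product: 13 (tributylstannyl)methyl ether of 12
Conditions: KH, 18-crown-6 (cat.), THF, 0 °C; Bu3SnCH2I, 25 °C
Reagents that add atoms: tributyl(iodomethyl)stannane, CCCC[Sn](CCCC)(CCCC)CI
Why: Williamson etherification of the potassium alkoxide gives the substrate for a Still–Wittig rearrangement.

Step 11
Reactants: 13 (tributylstannyl)methyl ether
Product: 15 homoallylic alcohol [6-(1,3-dioxolan-2-yl)-5-(tert-butyldimethylsilyloxy)-2,6-dimethylcyclohex-2-en-1-yl]methanol (CH2OH = C9 on the β face of C10 and cis to the C15 methyl), via lithiomethyl ether 14 (not isolated)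
Conditions: nBuLi, THF, −78 → −20 °C; aq. NH4Cl
Reagents that add atoms: none
Why: Tin–lithium exchange gives an α-alkoxymethyl-lithium whose [2,3]-Wittig (Still–Wittig) rearrangement is suprafacial, so the β C12–O bond is exchanged for a β C10–C9 bond next to the quaternary C1 and the olefin moves to C11=C12.

Step 12
Reactants: 15 homoallylic alcohol
Product: 16 C9 aldehyde (formyl group on C10, β)
Conditions: Dess–Martin periodinane, NaHCO3, CH2Cl2, 0 °C
Reagents that add atoms: none
Why: Dess–Martin oxidation under buffered, non-basic conditions spares the epimerisable β,γ-unsaturated aldehyde.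

Step 13
Reactants: 16 C9 aldehyde; 17 methoxyallene
Product: 18 (9R)-allenyl carbinol (C9–OH; C8 carries OMe and the allene C7=C6H2)
Conditions: 17, nBuLi, THF, −40 °C; then 16, −78 °C; aq. NH4Cl
Reagents that add atoms: none
Why: 1,2-Addition of lithiated methoxyallene (an acryloyl anion equivalent) under Felkin–Anh control, with the quaternary C1 as the large group anti to the nucleophile, should set C9 as drawn.

Step 14
Reactants: 18 (9R)-allenyl carbinol; 19 bromoacetyl bromide
Product: 20 9-O-bromoacetate of 18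
Conditions: pyridine, CH2Cl2, −40 → 0 °C
Reagents that add atoms: none
Why: Acylation under mild base attaches the two-carbon C19–C17 unit as a tether and leaves the acid-labile allenyl ether untouched.

Step 15
Reactants: 20 9-O-bromoacetate
Product: 21 α-(bromoacetoxy) vinyl ketone (C8 ketone, C7=C6H2 vinyl)
Conditions: oxalic acid (aq.), THF, 0 °C
Reagents that add atoms: water, O
Why: The 1-methoxyallene is an enol ether and is hydrolysed by dilute acid to the vinyl ketone much faster than the dioxolane or the silyl ether are cleaved.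

Step 16
Reactants: 21 α-(bromoacetoxy) vinyl ketone
Product: 23 (8S,9R)-hydroxy lactone (temporary γ-lactone C9–O–C19(=O)–C17H2–C8; 8-OH cis to C10 and vinyl trans to C10 on the lactone), via samarium enolate 22 (not isolated)
Conditions: SmI2 (2.2 equiv), THF, −78 °C; aq. NH4Cl
Reagents that add atoms: none
Why: Intramolecular samarium Reformatsky reaction; divalent samarium reduces the α-bromo ester faster than the ketone, and the trivalent samarium enolate adds to the C8 ketone through a chelated five-membered transition state in which the vinyl group lies trans to the C10 substituent of the forming ring.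

Step 17
Reactants: 23 hydroxy lactone
Product: 24 (17R)-17-methyl hydroxy lactone (C18 methyl trans to the 8-OH)
Conditions: LiN(iPr)2 (2.5 equiv), THF–DMPU, −78 → −40 °C; MeI, −78 °C; aq. NH4Cl
Reagents that add atoms: iodomethane, CI
Why: Alkylation of the alkoxide–enolate dianion of a β-hydroxy-γ-lactone (Fráter–Seebach type) occurs anti to the β-oxido group, which should place the methyl trans to the hydroxyl.

Step 18
Reactants: 24 17-methyl hydroxy lactone
Product: 25 triol (9-OH, 8-OH, C19H2OH; C14–OTBS and C2 dioxolane kept)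
Conditions: LiAlH4, THF, 0 °C
Reagents that add atoms: none
Why: Hydride reduction opens the temporary lactone, after it has set C8 and C17, to the C9/C19 diol.

Step 19
Reactants: 25 triol
Product: 26 8,19-O-di-tert-butylsilylene derivative (free 9-OH)
Conditions: tBu2Si(OTf)2, 2,6-lutidine, CH2Cl2, 0 °C
Reagents that add atoms: di-tert-butylsilyl bis(trifluoromethanesulfonate), CC(C)(C)[Si](OS(=O)(=O)C(F)(F)F)(OS(=O)(=O)C(F)(F)F)C(C)(C)C
Why: The silylene bridges the 1,3-related tertiary C8 and primary C19 hydroxyls as a six-membered ring in preference to the strained five-membered alternative, so only the C9 hydroxyl stays free and no hydroxyl can later form a lactol with the C2 aldehyde.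

Step 20
Reactants: 26 silylene with free 9-OH
Product: 27 9-acetate
Conditions: Ac2O, DMAP, pyridine, CH2Cl2, 25 °C
Reagents that add atoms: acetic anhydride, CC(=O)OC(C)=O
Why: DMAP-catalysed acetylation of the single free secondary hydroxyl.

Step 21
Reactants: 27 9-acetate
Product: 28 C2 aldehyde (formyl group on the quaternary C1)
Conditions: In(OTf)3 (5 mol %), acetone–H2O, 25 °C
Reagents that add atoms: water, O
Why: Lewis-acid-catalysed acetal hydrolysis near neutral pH releases the neopentyl aldehyde without touching the silyl groups or the acetate.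

Step 22
Reactants: 28 C2 aldehyde; 29 4-(trimethylsilyl)but-3-yn-2-one
Product: 30 (2R)-β-hydroxy ynone (C2–OH, C3H2, C4 ketone, C5≡C6–SiMe3)
Conditions: Et2Zn (40 mol %), ProPhenol (20 mol %), 4 Å molecular sieves, THF, 0 °C
Reagents that add atoms: none
Why: Direct catalytic asymmetric aldol addition of a methyl ynone under dinuclear zinc–ProPhenol catalysis; C2 is set by the catalyst, the ligand enantiomer being chosen for Re-face attack on the non-enolisable aldehyde.

Step 23
Reactants: 30 β-hydroxy ynone
Product: 31 2-O-acetyl propargylic alcohol (C4–OH anti to C2–OAc)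
Conditions: SmI2 (30 mol %), MeCHO (8 equiv), THF, −10 °C
Reagents that add atoms: acetaldehyde, CC=O
Why: Evans–Tishchenko reduction; the C2 hydroxyl forms a samarium-bound hemiacetal with acetaldehyde that delivers hydride intramolecularly to the C4 ketone, giving the 1,3-anti alcohol and leaving the acetate on O2.

Step 24
Reactants: 31 2-O-acetyl propargylic alcohol
Product: 32 4-O-butanoate
Conditions: (PrCO)2O, DMAP, pyridine, CH2Cl2, 0 °C
Reagents that add atoms: butanoic anhydride, CCCC(=O)OC(=O)CCC
Why: Esterification of the only free hydroxyl places the butanoate on O4.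

Step 25
Reactants: 32 4-O-butanoate
Product: 33 terminal alkyne triol (14-OH, 8-OH, C19H2OH)
Conditions: TBAF, AcOH (1:1), THF, 0 → 45 °C
Reagents that add atoms: none
Why: Buffered fluoride removes the alkynyl silane, the silylene and the hindered silyl ether in one operation without acyl migration.

Step 26
Reactants: 33 terminal alkyne triol
Product: 35 alkyne hydroxy acid (C19 carboxylic acid; 14-OH and 8-OH free), via aldehyde 34 (not isolated)
Conditions: TEMPO (20 mol %), PhI(OAc)2 (2.5 equiv), MeCN–H2O, 25 °C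
Reagents that add atoms: water, O
Why: Nitroxyl-catalysed oxidation is selective for the primary alcohol, which is taken through the aldehyde hydrate to the acid while the hindered secondary and the tertiary hydroxyls remain.

Step 27
Reactants: 35 alkyne hydroxy acid
Product: 37 (6Z)-ten-membered diene acid (ring C1–C10; exocyclic C5=C16H2 and ring C6=C7), via triene 36 (not isolated)
Conditions: second-generation Grubbs catalyst RuCl2(H2IMes)(PCy3)(=CHPh) (15 mol %), ethene (1 atm), toluene (2 mM), 60 °C; then argon sparge, 80 °C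
Reagents that add atoms: ethene, C=C
Why: Enyne cross-metathesis of the terminal alkyne with ethene gives the 2-substituted buta-1,3-diene, whose vinyl group then undergoes ring-closing metathesis with the C7 vinyl group; the trans-disposed chains on the cyclohexene pre-organise closure, and the ten-membered ring is expected to take the cis C6=C7 geometry.

Step 28
Reactants: 37 (6Z)-ten-membered diene acid
Product: 38 14-O-deacetyl target (γ-lactone O–C7 closed, (5Z)-olefin, 16-OAc)
Conditions: Pd(OAc)2 (10 mol %), p-benzoquinone (2 equiv), LiOAc (0.5 equiv), AcOH–acetone (1:4), 25 °C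
Reagents that add atoms: acetic acid, CC(O)=O
Why: Divalent palladium binds the C16=C5–C6=C7 diene, and the C19 carboxyl, held two atoms from C7 on C8, adds to the diene terminus C7 to give an η3-allyl palladium complex over C6–C5–C16, which acetate opens at the primary terminus C16 while benzoquinone reoxidises the zerovalent palladium released. The closest known reaction type is the palladium diacetate/benzoquinone 1,4-oxylactonisation (1,4-diacyloxylation) of conjugated diene carboxylic acids. The γ-lactone closes 5-exo-trig by O–C7 bond formation; eight-membered closure at C16 and 6-endo attack at C6 are disfavoured. C7 is the only new stereocentre and is controlled by C8: allylic 1,3-strain with C5 turns the small C8 hydroxyl into the plane of the cis C6=C7 bond, so the C17 arm can deliver the carboxylate to one face only and the lactone becomes trans-fused to the ten-membered ring (H7 anti to 8-OH). The step needs 1,4- over 1,2-regioselectivity and the Z C5=C6 geometry; the first is secured by the primary versus secondary allyl termini, the second by the ring, because syn–anti equilibration of the allyl complex leads to the less strained cis-cyclodecene and only that isomer keeps C16 out of reach of the 8-OH. The free 14-OH and 8-OH, the esters and the trisubstituted C11=C12 olefin should be inert to this catalyst system.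

Step 29
Reactants: 38 14-O-deacetyl target
Product: 39 CNP0290502.1 (target)
Conditions: Ac2O, DMAP, pyridine, CH2Cl2, 25 °C
Reagents that add atoms: acetic anhydride, CC(=O)OC(C)=O
Why: DMAP-catalysed acetylation of the remaining secondary 14-OH; the tertiary 8-OH next to the lactone is too hindered to react under these conditions.

## Compound list

1 | 2-methylcyclohexane-1,3-dione | CC1C(=O)CCCC1=O | starting material
2 | allyl bromide (3-bromoprop-1-ene) | C=CCBr | starting material
3 | 2-allyl-2-methylcyclohexane-1,3-dione | C=CCC1(C)C(=O)CCCC1=O | intermediate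
4 | (2S,3S)-2-allyl-3-hydroxy-2-methylcyclohexan-1-one | C=CC[C@@]1(C)[C@@H](O)CCCC1=O | intermediate
5 | (2S,3S)-2-allyl-3-(tert-butyldimethylsilyloxy)-2-methylcyclohexan-1-one | C=CC[C@@]1(C)[C@@H](O[Si](C)(C)C(C)(C)C)CCCC1=O | intermediate
6 | (2S,3S)-3-(tert-butyldimethylsilyloxy)-2-methyl-2-[(E)-prop-1-enyl]cyclohexan-1-one | C/C=C/[C@@]1(C)[C@@H](O[Si](C)(C)C(C)(C)C)CCCC1=O | intermediate
7 | (1R,6S)-6-(tert-butyldimethylsilyloxy)-1-methyl-2-oxocyclohexane-1-carbaldehyde | O=C[C@@]1(C)[C@@H](O[Si](C)(C)C(C)(C)C)CCCC1=O | intermediate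
8 | (2R,3S)-3-(tert-butyldimethylsilyloxy)-2-(1,3-dioxolan-2-yl)-2-methylcyclohexan-1-one | C1COC(O1)[C@@]2(C)[C@@H](O[Si](C)(C)C(C)(C)C)CCCC2=O | intermediate
9 | (2R,3S)-3-(tert-butyldimethylsilyloxy)-2-(1,3-dioxolan-2-yl)-2,6-dimethylcyclohexan-1-one (C6 epimers) | C1COC(O1)[C@@]2(C)[C@@H](O[Si](C)(C)C(C)(C)C)CCC(C)C2=O | intermediate
10 | (5S,6R)-5-(tert-butyldimethylsilyloxy)-6-(1,3-dioxolan-2-yl)-2,6-dimethylcyclohex-2-en-1-one | C1COC(O1)[C@@]2(C)[C@@H](O[Si](C)(C)C(C)(C)C)CC=C(C)C2=O | intermediate
11 | β-epoxy ketone: 2,3-epoxide of 10, epoxide oxygen cis to the C6 methyl, trans to OTBS | C1COC(O1)[C@@]2(C)[C@@H](O[Si](C)(C)C(C)(C)C)C[C@@H]3O[C@]3(C)C2=O | intermediate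
12 | 4-(1,3-dioxolan-2-yl)-5-(tert-butyldimethylsilyloxy)-2,4-dimethylcyclohex-2-en-1-ol, OH cis to the C4 methyl, trans to OTBS (12β-OH, C10=C11) | C1COC(O1)[C@@]2(C)[C@@H](O[Si](C)(C)C(C)(C)C)C[C@H](O)C(C)=C2 | intermediate
13 | (tributylstannyl)methyl ether of 12 | C1COC(O1)[C@@]2(C)[C@@H](O[Si](C)(C)C(C)(C)C)C[C@H](OC[Sn](CCCC)(CCCC)CCCC)C(C)=C2 | intermediate
14 | lithiomethyl ether of 12 | C1COC(O1)[C@@]2(C)[C@@H](O[Si](C)(C)C(C)(C)C)C[C@H](OC[Li])C(C)=C2 | intermediate
15 | [6-(1,3-dioxolan-2-yl)-5-(tert-butyldimethylsilyloxy)-2,6-dimethylcyclohex-2-en-1-yl]methanol, CH2OH (C9) cis to the C6 methyl, OTBS trans to it | C1COC(O1)[C@@]2(C)[C@@H](O[Si](C)(C)C(C)(C)C)CC=C(C)[C@@H]2CO | intermediate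
16 | C9 aldehyde: the carbaldehyde corresponding to 15 | C1COC(O1)[C@@]2(C)[C@@H](O[Si](C)(C)C(C)(C)C)CC=C(C)[C@@H]2C=O | intermediate
17 | methoxyallene (1-methoxypropa-1,2-diene) | COC=C=C | starting material
18 | (9R)-allenyl carbinol: 1-(ring C10)-2-methoxybuta-2,3-dien-1-ol | C1COC(O1)[C@@]2(C)[C@@H](O[Si](C)(C)C(C)(C)C)CC=C(C)[C@@H]2[C@@H](O)C(OC)=C=C | intermediate
19 | bromoacetyl bromide | BrCC(Br)=O | starting material
20 | 9-O-bromoacetate of 18 | C1COC(O1)[C@@]2(C)[C@@H](O[Si](C)(C)C(C)(C)C)CC=C(C)[C@@H]2[C@@H](OC(=O)CBr)C(OC)=C=C | intermediate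
21 | (9R)-9-(bromoacetoxy) vinyl ketone (C8=O, C7=C6H2) | C1COC(O1)[C@@]2(C)[C@@H](O[Si](C)(C)C(C)(C)C)CC=C(C)[C@@H]2[C@@H](OC(=O)CBr)C(=O)C=C | intermediate
22 | samarium enolate of 21 (diiodosamarium ketene acetal) | C1COC(O1)[C@@]2(C)[C@@H](O[Si](C)(C)C(C)(C)C)CC=C(C)[C@@H]2[C@@H](OC(=C)O[Sm](I)I)C(=O)C=C | intermediate
23 | (8S,9R)-8-hydroxy-8-vinyl 9,19-lactone (γ-lactone C9–O–C19(=O)–C17H2–C8), OH cis to C10 | C1COC(O1)[C@@]2(C)[C@@H](O[Si](C)(C)C(C)(C)C)CC=C(C)[C@@H]2[C@H]3OC(=O)C[C@]3(O)C=C | intermediate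
24 | (17R)-17-methyl derivative of 23, methyl trans to the 8-OH | C1COC(O1)[C@@]2(C)[C@@H](O[Si](C)(C)C(C)(C)C)CC=C(C)[C@@H]2[C@H]3OC(=O)[C@H](C)[C@]3(O)C=C | intermediate
25 | triol: 9-OH, 8-OH (tertiary, vinyl), C19H2OH; C8, C9, C17 as in 39 | C1COC(O1)[C@@]2(C)[C@@H](O[Si](C)(C)C(C)(C)C)CC=C(C)[C@@H]2[C@@H](O)[C@@](O)(C=C)[C@@H](C)CO | intermediate
26 | 8,19-O-(di-tert-butylsilylene) derivative of 25 | C1COC(O1)[C@@]2(C)[C@@H](O[Si](C)(C)C(C)(C)C)CC=C(C)[C@@H]2[C@@H](O)[C@]3(C=C)O[Si](C(C)(C)C)(C(C)(C)C)OC[C@@H]3C | intermediate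
27 | 9-O-acetate of 26 | C1COC(O1)[C@@]2(C)[C@@H](O[Si](C)(C)C(C)(C)C)CC=C(C)[C@@H]2[C@@H](OC(C)=O)[C@]3(C=C)O[Si](C(C)(C)C)(C(C)(C)C)OC[C@@H]3C | intermediate
28 | C2 aldehyde: 27 with the dioxolane replaced by CHO | O=C[C@@]1(C)[C@@H](O[Si](C)(C)C(C)(C)C)CC=C(C)[C@@H]1[C@@H](OC(C)=O)[C@]2(C=C)O[Si](C(C)(C)C)(C(C)(C)C)OC[C@@H]2C | intermediate
29 | 4-(trimethylsilyl)but-3-yn-2-one | CC(=O)C#C[Si](C)(C)C | starting material
30 | (2R)-β-hydroxy ynone: C2–OH, C4=O, C5≡C6–SiMe3 | C[Si](C)(C)C#CC(=O)C[C@@H](O)[C@@]1(C)[C@@H](O[Si](C)(C)C(C)(C)C)CC=C(C)[C@@H]1[C@@H](OC(C)=O)[C@]2(C=C)O[Si](C(C)(C)C)(C(C)(C)C)OC[C@@H]2C | intermediate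
31 | (2R,4R)-2-O-acetyl-4-hydroxy alkyne (2,4-anti) | C[Si](C)(C)C#C[C@H](O)C[C@@H](OC(C)=O)[C@@]1(C)[C@@H](O[Si](C)(C)C(C)(C)C)CC=C(C)[C@@H]1[C@@H](OC(C)=O)[C@]2(C=C)O[Si](C(C)(C)C)(C(C)(C)C)OC[C@@H]2C | intermediate
32 | 4-O-butanoate of 31 | C[Si](C)(C)C#C[C@H](OC(=O)CCC)C[C@@H](OC(C)=O)[C@@]1(C)[C@@H](O[Si](C)(C)C(C)(C)C)CC=C(C)[C@@H]1[C@@H](OC(C)=O)[C@]2(C=C)O[Si](C(C)(C)C)(C(C)(C)C)OC[C@@H]2C | intermediate
33 | terminal alkyne triol: 2-OAc, 4-OBu, 9-OAc; free 14-OH, 8-OH, C19H2OH | C#C[C@H](OC(=O)CCC)C[C@@H](OC(C)=O)[C@@]1(C)[C@@H](O)CC=C(C)[C@@H]1[C@@H](OC(C)=O)[C@@](O)(C=C)[C@@H](C)CO | intermediate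
34 | C19 aldehyde corresponding to 33 | C#C[C@H](OC(=O)CCC)C[C@@H](OC(C)=O)[C@@]1(C)[C@@H](O)CC=C(C)[C@@H]1[C@@H](OC(C)=O)[C@@](O)(C=C)[C@@H](C)C=O | intermediate
35 | alkyne hydroxy acid (C19 carboxylic acid; C5≡C6H alkyne, C7 vinyl on C8) | C#C[C@H](OC(=O)CCC)C[C@@H](OC(C)=O)[C@@]1(C)[C@@H](O)CC=C(C)[C@@H]1[C@@H](OC(C)=O)[C@@](O)(C=C)[C@@H](C)C(O)=O | intermediate
36 | triene acid: C4–C5(=CH2)–CH=CH2 diene and C7 vinyl | C=CC(=C)[C@H](OC(=O)CCC)C[C@@H](OC(C)=O)[C@@]1(C)[C@@H](O)CC=C(C)[C@@H]1[C@@H](OC(C)=O)[C@@](O)(C=C)[C@@H](C)C(O)=O | intermediate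
37 | (6Z)-ten-membered seco-acid: ring C1–C10, exocyclic C5=C16H2, C6=C7, 8-OH, C17H(CH3)–C19OOH, 14-OH | CCCC(=O)O[C@@H]1C[C@@H](OC(C)=O)[C@@]2(C)[C@@H](O)CC=C(C)[C@@H]2[C@@H](OC(C)=O)[C@@](O)(/C=C\C1=C)[C@@H](C)C(O)=O | intermediate
38 | 14-O-deacetyl target (all stereocentres of 39, free 14-OH) | CCCC(=O)O[C@@H]1C[C@@H](OC(C)=O)[C@@]2(C)[C@@H](O)CC=C(C)[C@@H]2[C@@H](OC(C)=O)[C@@]2(O)[C@H](/C=C\1COC(C)=O)OC(=O)[C@@H]2C | intermediate
39 | CNP0290502.1, (1R,2R,4R,5Z,7S,8S,9R,10S,14S,17R) | CCCC(=O)O[C@@H]1C[C@@H](OC(C)=O)[C@@]2(C)[C@@H](OC(C)=O)CC=C(C)[C@@H]2[C@@H](OC(C)=O)[C@@]2(O)[C@H](/C=C\1COC(C)=O)OC(=O)[C@@H]2C | target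

## Step count and risks

Total step count: 29. Longest linear sequence: 29 steps (from 1; 2, 17, 19 and 29 are bought).

Steps most likely to fail:

Step 27 (ring closure to the ten-membered ring). Intermolecular metathesis to oligomers may outrun closure, the C7 vinyl group on the quaternary C8 may not engage, or closure may occur through the 1,1-disubstituted diene terminus to a nine-membered ring.

Step 28 (key step). The carboxylate may add to the wrong face of C7, acetate may attack the allyl complex at C6 (1,2-addition), or the hindered diene may not react with the catalyst. The fallback uses electrophilic instead of oxidative activation and sets out from 37. Iodolactonisation in the 1,4-sense (I2, NaHCO3, MeCN, 0 °C; iodine to C16, carboxylate to C7 under the same C8 control) should give the allylic iodide lactone F1. Displacement of the primary allylic iodide by acetate (AgOAc, AcOH, 25 °C) returns to the route at 38.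

Step 16 (temporary lactone). Electron transfer to the vinyl ketone or reductive cleavage of the α-acyloxy ketone may compete with reduction of the C–Br bond, and the facial selectivity at C8 may be poor. The fallback makes the C8–C17 bond intermolecularly under chelation control and sets out from 18. Mild acid hydrolysis (oxalic acid, THF–H2O, 0 °C) gives the α-hydroxy vinyl ketone F2. Addition of the lithium enolate of ethyl acetate (3 equiv, THF, −78 °C) to the lithium alkoxide-chelated ketone, anti to C10 by the Cram chelation model, gives the dihydroxy ester F3. F3 lactonises onto the C9 hydroxyl (PPTS, benzene, 50 °C), and the route is rejoined at 23.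

## Further compounds

F1 | step 28 | 16-iodo lactone (38 with iodine in place of the 16-acetoxy group) | CCCC(=O)O[C@@H]1C[C@@H](OC(C)=O)[C@@]2(C)[C@@H](O)CC=C(C)[C@@H]2[C@@H](OC(C)=O)[C@@]2(O)[C@H](/C=C\1CI)OC(=O)[C@@H]2C
F2 | step 16 | (9R)-9-hydroxy vinyl ketone | C1COC(O1)[C@@]2(C)[C@@H](O[Si](C)(C)C(C)(C)C)CC=C(C)[C@@H]2[C@@H](O)C(=O)C=C
F3 | step 16 | ethyl ester of the 8,9-dihydroxy-8-vinyl acid (open form of 23) | C1COC(O1)[C@@]2(C)[C@@H](O[Si](C)(C)C(C)(C)C)CC=C(C)[C@@H]2[C@@H](O)[C@@](O)(C=C)CC(=O)OCC
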